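(Its constants were chosen freely; what happens was integrated by code.)

The constants first: they are enough for a quick number.

| flask | starting material | second substrate | third substrate | gas | temperature | time |
|---|---|---|---|---|---|---|
| birch | 0.10 M | 0.100 M | 0.100 M | 6.8 mM (held) | 90 °C | 12 min |
| maple | 0.10 M | 0.100 M | 0.100 M | 6.8 mM (held) | 70 °C | 12 min |
| larch | 0.10 M | 0.100 M | 0.100 M | 6.8 mM (held) | 50 °C | 12 min |

    third substrate + reagent → third product (k1 = 3.8 /M/min, Ea1 = 43.0 kJ/mol)
    second substrate + reagent → second product (k2 = 0.42 /M/min, Ea2 = 57.0 kJ/mol)
    gas ⇌ reagent, rate k3*(csat - [reagent]) (k3 = 44 /min, csat = 6.8 mM)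
    reagent ⇌ dormant form (K4 = 9.0, k4 = 0.012 /min, Ea4 = 90.0 kJ/mol, ΔH4 = 6.00 kJ/mol)
    starting material + reagent → target (k5 = 10 /M/min, Ea5 = 53.0 kJ/mol)
    starting material + target → side product (k6 = 0.92 /M/min, Ea6 = 58.0 kJ/mol)
    (constants at 50 °C)

- in percentages every species weighs as the starting material in it: one side product counts as two
- at the start none of reagent is dissolved
- all constants are for 50 °C and move with temperature by the activation energies and enthalpies

- the best flask by amount of target, in percent of the starting material charged; "all alike" if 1.5 percentage points covers them all (birch / maple / larch / all alike)
- amount of target at the end, in percent of the starting material charged, birch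
- amount of target at the end, in percent of the starting material charged, maple
- amount of target at the end, in percent of the starting material charged, larch

Ask what the end must be, then how fast it comes. Gas feeds reagent at 44 /min per unit of deficit, faster than starting material takes it even in birch, at 8.78 /min, so I hold reagent near 6.8 mM. Target is then made at k5·[reagent]·[starting material] and eaten at k6·[target]·[starting material]. Starting material cancels in the ratio of the two, and that leaves one quantity, the balance level c, the target concentration at which target is eaten as fast as it is made:

c = k5·[reagent]/k6 = 0.0739 M in larch

With S the starting material spent and P the target at that point, integrating gives: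

S = 2·c·ln(c/(c − P)) − P

The eating step is steeper by 5.00 kJ/mol, so k6/k5 grows 1.23 times from larch to birch, and c shrinks by that. I take the root of it for maple, since 70 °C lies midway. With reagent held, starting material decays in pseudo-first-order fashion; counting the reagent step alone overstates what is left at 12 min.

Larch: S/c = 1.35 for the whole charge, end value 46.4 %; 44.2 % left, so target 33.6 %.

Maple: c = 0.0667 M, S/c = 1.50, end value 44.0 %; 8.91 % left, so target 42.1 %.

Birch: c = 0.0602 M, S/c = 1.66, target 41.6 %, the charge spent.

Birch is my softest figure: by my estimate its early demand holds reagent near 83.4 % of saturation, which lowers c, so I keep it under maple.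

The forecast says 37.5 % for birch (35.5 % to 39.5 %), 42.5 % for maple (40.5 % to 44.5 %) and 36.5 % for larch (34.5 % to 38.5 %), “leaving maple as the best compromise”. It stands below my birch and above my larch.

The flasks give 38.9 % in birch, 42.4 % in maple and 36.5 % in larch, so maple is best.

The main loss in birch is the eating step: struck out, birch ends at 99.9 % target instead of 38.9 %. The neighbour of maple charged with 0.060 M has S/c = 0.899, which gives 56.1 % for a spent charge; that flask, with 3.1 % of its starting material left, ends at 54.1 %.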